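Slowness ends early in the elm flask, which is the asked flask followed so far: from 20.0 h to 96.0 h its target stays between 21 % and 25 %.

| setting | elm | cedar | flask |
|---|---|---|---|
| starting material | 0.050 M | 0.050 M | 0.050 M |
| reagent | 0.0525 M | 0.0525 M | 0.0525 M |
| second substrate | 0.025 M | 0.013 M | 0.0250 M |
| remark | the very flask that is asked about, followed so far | run made earlier |  |
| time |  |  | 5.0 d |

- elm (time / h: target / %): 20.0: 24; 40.0: 25; 60.0: 21; 72.0: 22; 96.0: 23
- cedar (time / h: target / %): 0.500: 43; 1.00: 36; 1.33: 34; 2.00: 32; 2.50: 28

(scatter of a reading: 1.5 percentage points)

- Thursday's: at 5.0 d add reagent, 50.0 % of the amount charged, then wait 40 h
- Monday's: at 5.0 d add starting material, 50.0 % of the amount charged, then wait 40 h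
- Wednesday's: change nothing and wait 40 h more
- Friday's: at 5.0 d take out 90 % of the target then present, then wait 40 h

- target taken out counts as made
- reactions considered so far: starting material + reagent -> target; second substrate + reagent -> second product; starting material + second substrate -> cross product; reagent + target -> over-reaction product; target <-> isomer of the product
- additions bring no volume worth counting

- target, in percent of the starting material first charged, at 5.0 d
- what to do for the largest gain in target; "none" if nothing gains more than 2 percentage points (Thursday's / Monday's / Wednesday's / Friday's / none)
- target present, with what was taken out counted in, in percent of the starting material first charged, after Thursday's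
- target present, with what was taken out counted in, in percent of the starting material first charged, after Monday's

On the fastest rung, the cedar flask already holds 43 % target at 0.500 h, so the first couplings run on that scale or shorter. On the next rung, lasting hours, cedar target falls to 28 % at 2.50 h. On the last rung the elm flask stands still at a mean of 23.0 %, which is the reckoning here for now, and waiting longer should add nothing.

What Thursday's addition meets in the asked flask can be reckoned from a reagent ledger. Each starting material and each second substrate needs one reagent, but a pair joined as cross product needs none. Over-reaction aside:

c(cross product) at break-even = 0.5 × (c(starting material) + c(second substrate) − c(reagent)) = 22.5 % of the starting material charged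

This break-even cross product is the amount at which reagent exactly covers both substrates. Below it, the reagent shortfall is twice the gap.

With no cross product at all, the shortfall is twice break-even, 45.0 %, less than Thursday's addition, worth 52.5 % of the starting material. So, over-reaction aside, Thursday's reagent should cover both substrates and still have some over to meet target, and this reckoning leaves the size of the effect open.

The forecast gives 23 % now, Friday's as best, 31 % after Thursday's and 23 % after Monday's, holding that “Adding reagent converts the leftover”.

The flask gives 22.4 %. Friday's gains 13 percentage points, more than any other option; Monday's leaves 22.4 %.

    starting material + reagent → target (k = 0.0323 /M/s)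
    second substrate + reagent → second product (k = 0.0374 /M/s)
    starting material + second substrate → cross product (k = 0.0336 /M/s)
    reagent + target → over-reaction product (k = 0.00236 /M/s)
    target ⇌ isomer of the product (K = 2.00, k = 3.12 × 10⁻⁴ /s)

The asked flask stands at 23.5 % cross product at the asked time, near break-even, with over-reaction product at 5.65 %, 3.72 % of starting material and 0 % of the reagent charge left. Thursday's addition far exceeds that starting material, and in Thursday's flask target ends at 9.16 %, not the forecast's 31 %. In the neighbour flask with 0.032 M of reagent, break-even is 43.0 %, cross product reaches 33.1 % and over-reaction product 1.33 %, and twice the gap plus that over-reaction product comes to 21.1 %, with 21 % of the starting material left.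

(All runs are simulated on assumed constants; noise was put on by code.)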